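**Plan**

Numbering used: 3,7-dioxabicyclo[3.3.0]octane with ring fusion C1/C5, guaiacyl on C2, prenyloxyaryl on C6; ring 1 = C1–C2–O3–C4–C5, ring 2 = C5–C6–O7–C8–C1.
Retrosynthetic cuts in order: phenol O–Si; aryl–C2 (arylzinc on a C2 sulfonyl acetal); prenyl O–C; C2–O3 with C2=CH2 restored (vinyl as masked aldehyde, opens ring 1); C6–O7 (benzylic ether, opens ring 2); C5–C6 (aldol); C1–C2 (conjugate vinylation of 2(5H)-furanone).
Forward: vinyl lactone, aldol with silyl-protected vanillin, reduction, ring 2 by benzylic etherification, ring 1 by ozonolysis and acetalisation, silyl-to-prenyl exchange, sulfone, arylation at C2, desilylation.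
Enabling feature: C2 is bonded to ring oxygen O3, so it can be held as an acetal, armed with a phenylsulfonyl group and ionised to an oxocarbenium ion inside the cis-fused, V-shaped bicycle, whose convex face alone is open; one event then joins the differently protected guaiacyl ring and completes the fourth contiguous stereocentre.
Stereochemistry: C1 by rhodium/(S)-BINAP catalyst control, C5 by the anti aldol, C6 by trans-selective capture of a benzylic cation, C2 by convex-face attack.

Key step: step 10

Assumption: (S)-BINAP is taken to give the 4S vinyl lactone, by analogy with the sense of induction established for cyclic enones and unsaturated lactones; if the sense is reversed, (R)-BINAP is used.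

**Route**

Step 1
Reactants: 1 2(5H)-furanone
Product: 2 (4S)-4-ethenyloxolan-2-one
Conditions: potassium vinyltrifluoroborate (1.5 equiv), [Rh(cod)2]BF4 (3 mol %), (S)-BINAP (3.3 mol %), Et3N, toluene/H2O (10:1), 80 °C
Reagents that add atoms: potassium vinyltrifluoroborate, C=C[B-](F)(F)F.[K+]
Why: Hayashi–Miyaura rhodium-catalysed asymmetric conjugate addition, in which the vinyl–rhodium–BINAP species carbometalates one enantioface of the butenolide C=C and the resulting oxa-π-allyl rhodium is hydrolysed, should set C4 of the lactone (the future C1) under catalyst control.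

Step 2
Reactants: 3 vanillin
Product: 4 3-methoxy-4-(triisopropylsilyloxy)benzaldehyde
Conditions: TIPSCl, imidazole, DMF, rt
Reagents that add atoms: chlorotri(propan-2-yl)silane (TIPSCl), CC(C)[Si](Cl)(C(C)C)C(C)C
Why: Standard phenol silylation, chosen because the bulky aryl silyl ether should tolerate the amide base, LiAlH4, sulfonic acid and ozone of steps 3 to 6, which a prenyl ether would not survive.

Step 3
Reactants: 2 (4S)-4-ethenyloxolan-2-one; 4 3-methoxy-4-(triisopropylsilyloxy)benzaldehyde
Product: 6 (3S,4R)-4-ethenyl-3-{hydroxy[3-methoxy-4-(triisopropylsilyloxy)phenyl]methyl}oxolan-2-one as a mixture of carbinol epimers, via lithium enolate 5 (not isolated)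
Conditions: LiN(SiMe3)2 (1.1 equiv), THF, −78 °C; then 4, −78 °C; AcOH, −78 °C
Reagents that add atoms: none
Why: Aldol addition of the lactone lithium enolate, in which the aldehyde approaches the enolate face anti to the vinyl group so that C3 (future C5) is set trans to it by substrate control, the carbinol configuration being left open because step 5 is stereoconvergent at that carbon.

Step 4
Reactants: 6 aldol adduct
Product: 7 (2R,3R)-2-ethenyl-3-{hydroxy[3-methoxy-4-(triisopropylsilyloxy)phenyl]methyl}butane-1,4-diol as a mixture of carbinol epimers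
Conditions: LiAlH4, THF, 0 °C; then H2O
Reagents that add atoms: none
Why: Hydride reduction of the lactone to the 1,4-diol, fast enough at 0 °C that retro-aldol cleavage of the aluminium aldolate should not compete, and leaving the aryl silyl ether, the alkene and both stereocentres untouched.

Step 5
Reactants: 7 triol
Product: 8 [(2S,3R,4R)-4-ethenyl-2-[3-methoxy-4-(triisopropylsilyloxy)phenyl]oxolan-3-yl]methanol
Conditions: CSA (10 mol %), CH2Cl2, 0 °C to rt
Reagents that add atoms: none
Why: Acid-catalysed SN1 cyclodehydration through the para-silyloxybenzyl cation, which only the primary hydroxyl on the vinyl-bearing carbon can capture in a five-membered ring (the other would give an oxetane) and which closes anti to the neighbouring hydroxymethyl group, so both carbinol epimers should converge on the 2,3-trans tetrahydrofuran (sets the future C6).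

Step 6
Reactants: 8 vinyl tetrahydrofuran alcohol
Product: 10 (1R,5R,6S)-2-methoxy-6-[3-methoxy-4-(triisopropylsilyloxy)phenyl]-3,7-dioxabicyclo[3.3.0]octane as a mixture of C2 anomers, via lactol 9 (not isolated)
Conditions: O3, CH2Cl2/MeOH, −78 °C (Sudan Red 7B end point); Me2S, −78 °C to rt; then PPTS (cat.), MeOH, rt
Reagents that add atoms: methanol, CO
Why: Ozonolysis of the only alkene gives an aldehyde held cis to the hydroxymethyl group, which closes to the cis-fused lactol 9 (ring 1), and acid-catalysed acetalisation then exchanges the anomeric hydroxyl (the ozone-derived oxygen, lost as water) for methoxyl, fixing C2 at the aldehyde oxidation level in a base-stable form.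

Step 7
Reactants: 10 silyl-protected methyl acetal
Product: 12 (1R,5R,6S)-2-methoxy-6-[3-methoxy-4-(3-methylbut-2-enyloxy)phenyl]-3,7-dioxabicyclo[3.3.0]octane, via tetrabutylammonium phenoxide 11 (not isolated)
Conditions: Bu4NF (1.1 equiv), THF, 0 °C; then prenyl bromide (1.5 equiv), 0 °C to rt
Reagents that add atoms: 1-bromo-3-methylbut-2-ene (prenyl bromide), CC(C)=CCBr
Why: Fluoride desilylation followed in the same flask by Williamson etherification of the naked phenoxide at the primary allylic bromide, so that the prenyl alkene enters only after the oxidative cleavage of step 6.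

Step 8
Reactants: 12 prenylated methyl acetal
Product: 13 (1R,5R,6S)-6-[3-methoxy-4-(3-methylbut-2-enyloxy)phenyl]-2-(phenylsulfonyl)-3,7-dioxabicyclo[3.3.0]octane as a mixture of C2 anomers
Conditions: PhSO2H (3 equiv), CaCl2, CH2Cl2, rt
Reagents that add atoms: benzenesulfinic acid, O=S(O)c1ccccc1
Why: Acetal exchange through the ring oxocarbenium ion, with sulfinate captured at sulfur and CaCl2 binding the released methanol, is the standard entry to 2-(phenylsulfonyl) cyclic ethers and uses an acid weak enough that the aryl prenyl ether and the benzylic C6–O7 ether should survive.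

Step 9
Reactants: 14 4-bromo-2-methoxyphenol
Product: 15 (4-bromo-2-methoxyphenoxy)(tert-butyl)dimethylsilane
Conditions: TBSCl, imidazole, DMF, rt
Reagents that add atoms: tert-butylchlorodimethylsilane (TBSCl), CC(C)(C)[Si](C)(C)Cl
Why: Standard phenol silylation, which masks the acidic phenol for the organometallic chemistry of step 10, while the bromine para to oxygen fixes the ring position that will be bonded to C2.

Step 10
Reactants: 13 anomeric sulfone; 15 silylated aryl bromide
Product: 18 (1R,2S,5R,6S)-2-[4-(tert-butyldimethylsilyloxy)-3-methoxyphenyl]-6-[3-methoxy-4-(3-methylbut-2-enyloxy)phenyl]-3,7-dioxabicyclo[3.3.0]octane, via arylmagnesium bromide 16 (not isolated), via diarylzinc 17 (not isolated)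
Conditions: 15 (3 equiv), Mg, THF, 40 °C; ZnBr2 (1.5 equiv), THF, 0 °C to rt; then 13, THF, rt; aq NH4Cl
Reagents that add atoms: none
Why: The zinc and magnesium bromides that accompany diarylzinc 17 assist departure of benzenesulfinate from C2, the lone pair of ring oxygen O3 giving a bicyclic oxocarbenium ion, and an aryl group is transferred from zinc to C2 to form the aryl–C2 bond. The closest known reaction type is the substitution of 2-(phenylsulfonyl) tetrahydrofurans and tetrahydropyrans by aryl-, alkenyl- and alkynylzinc reagents, which is also the logic of C-aryl glycoside synthesis. No ring is closed in this step; both rings are already in place and serve only as the stereocontrol element. The new stereocentre C2 is set by the cis-fused bicycle: ring 2 with its C8 methylene shields the concave face of the planar C2=O3 cation, so the aryl group should enter on the convex face, cis to H1 and trans to C8, which is the 2S (exo) configuration of the target and the opposite of what hydride delivery to a 2-aryl oxocarbenium ion would give. The step needs ionisation at C2 only and a defined position on the arene: the first is secured because C2–S is the only bond flanked by an oxygen lone pair and a good leaving group under Lewis acids too mild (ZnBr2, MgBr2 in THF) to ionise the benzylic C6–O7 ether or the prenyl ether, the second because the carbon–zinc bond sits where the bromine of 15 was. The anomer composition of 13 is irrelevant because both anomers give the same cation.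

Step 11
Reactants: 18 silyl-protected target
Product: 19 (1R,2S,5R,6S)-2-(4-hydroxy-3-methoxyphenyl)-6-[3-methoxy-4-(3-methylbut-2-enyloxy)phenyl]-3,7-dioxabicyclo[3.3.0]octane (target)
Conditions: Bu4NF, AcOH, THF, 0 °C
Reagents that add atoms: none
Why: Buffered fluoride desilylation of the aryl silyl ether, in which acetic acid protonates the phenoxide as it forms so that the para-hydroxybenzylic ether is not exposed to base, and to which no other group in the molecule should respond.

**Compound list**

1 | 2(5H)-furanone | O=C1C=CCO1 | starting material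
2 | (4S)-4-ethenyloxolan-2-one | O=C1C[C@@H](C=C)CO1 | intermediate
3 | vanillin (4-hydroxy-3-methoxybenzaldehyde) | COc1cc(C=O)ccc1O | starting material
4 | 3-methoxy-4-(triisopropylsilyloxy)benzaldehyde | COc1cc(C=O)ccc1O[Si](C(C)C)(C(C)C)C(C)C | intermediate
5 | lithium enolate of 2 (lithium 4-ethenyl-4,5-dihydrofuran-2-olate, C4 unchanged; not isolated) | C=C[C@H]1COC([O-])=C1.[Li+] | intermediate
6 | (3S,4R)-4-ethenyl-3-{hydroxy[3-methoxy-4-(triisopropylsilyloxy)phenyl]methyl}oxolan-2-one, both carbinol epimers | C=C[C@H]1COC(=O)[C@@H]1C(O)c1ccc(O[Si](C(C)C)(C(C)C)C(C)C)c(OC)c1 | intermediate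
7 | (2R,3R)-2-ethenyl-3-{hydroxy[3-methoxy-4-(triisopropylsilyloxy)phenyl]methyl}butane-1,4-diol, both carbinol epimers | C=C[C@@H](CO)[C@H](CO)C(O)c1ccc(O[Si](C(C)C)(C(C)C)C(C)C)c(OC)c1 | intermediate
8 | [(2S,3R,4R)-4-ethenyl-2-[3-methoxy-4-(triisopropylsilyloxy)phenyl]oxolan-3-yl]methanol | C=C[C@H]1CO[C@H](c2ccc(O[Si](C(C)C)(C(C)C)C(C)C)c(OC)c2)[C@H]1CO | intermediate
9 | (1R,5R,6S)-6-[3-methoxy-4-(triisopropylsilyloxy)phenyl]-3,7-dioxabicyclo[3.3.0]octan-2-ol, both C2 anomers (not isolated) | OC1OC[C@H]2[C@@H]1CO[C@@H]2c1ccc(O[Si](C(C)C)(C(C)C)C(C)C)c(OC)c1 | intermediate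
10 | (1R,5R,6S)-2-methoxy-6-[3-methoxy-4-(triisopropylsilyloxy)phenyl]-3,7-dioxabicyclo[3.3.0]octane, both C2 anomers | COC1OC[C@H]2[C@@H]1CO[C@@H]2c1ccc(O[Si](C(C)C)(C(C)C)C(C)C)c(OC)c1 | intermediate
11 | tetrabutylammonium phenoxide obtained by O-desilylation of 10 (not isolated) | COC1OC[C@H]2[C@@H]1CO[C@@H]2c1ccc([O-])c(OC)c1.CCCC[N+](CCCC)(CCCC)CCCC | intermediate
12 | (1R,5R,6S)-2-methoxy-6-[3-methoxy-4-(3-methylbut-2-enyloxy)phenyl]-3,7-dioxabicyclo[3.3.0]octane, both C2 anomers | COC1OC[C@H]2[C@@H]1CO[C@@H]2c1ccc(OCC=C(C)C)c(OC)c1 | intermediate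
13 | (1R,5R,6S)-6-[3-methoxy-4-(3-methylbut-2-enyloxy)phenyl]-2-(phenylsulfonyl)-3,7-dioxabicyclo[3.3.0]octane, both C2 anomers | O=S(=O)(c1ccccc1)C1OC[C@H]2[C@@H]1CO[C@@H]2c1ccc(OCC=C(C)C)c(OC)c1 | intermediate
14 | 4-bromo-2-methoxyphenol | COc1cc(Br)ccc1O | starting material
15 | (4-bromo-2-methoxyphenoxy)(tert-butyl)dimethylsilane | COc1cc(Br)ccc1O[Si](C)(C)C(C)(C)C | intermediate
16 | [4-(tert-butyldimethylsilyloxy)-3-methoxyphenyl]magnesium bromide (not isolated) | COc1cc([Mg]Br)ccc1O[Si](C)(C)C(C)(C)C | intermediate
17 | bis[4-(tert-butyldimethylsilyloxy)-3-methoxyphenyl]zinc (not isolated) | COc1cc([Zn]c2ccc(O[Si](C)(C)C(C)(C)C)c(OC)c2)ccc1O[Si](C)(C)C(C)(C)C | intermediate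
18 | (1R,2S,5R,6S)-2-[4-(tert-butyldimethylsilyloxy)-3-methoxyphenyl]-6-[3-methoxy-4-(3-methylbut-2-enyloxy)phenyl]-3,7-dioxabicyclo[3.3.0]octane | COc1cc([C@H]2OC[C@H]3[C@@H]2CO[C@@H]3c2ccc(OCC=C(C)C)c(OC)c2)ccc1O[Si](C)(C)C(C)(C)C | intermediate
19 | (1R,2S,5R,6S)-2-(4-hydroxy-3-methoxyphenyl)-6-[3-methoxy-4-(3-methylbut-2-enyloxy)phenyl]-3,7-dioxabicyclo[3.3.0]octane | COc1cc([C@H]2OC[C@H]3[C@@H]2CO[C@@H]3c2ccc(OCC=C(C)C)c(OC)c2)ccc1O | target

**Count and risks**

Total step count: 11. Longest linear sequence: 9 steps (steps 1, 3, 4, 5, 6, 7, 8, 10, 11).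

Most likely to fail, first: step 10. The mild zinc and magnesium halides may ionise the sulfone too slowly, benzenesulfinic acid may be lost by elimination toward the cyclic enol ether, or part of the aryl transfer may take place on the concave face. The fallback sets out from 12 and comes back at 18, replacing substitution at the acetal carbon by carbonyl addition and SN1 etherification. The methyl acetal is hydrolysed (AcOH/H2O/THF, 45 °C) to the lactol (1R,5R,6S)-6-[3-methoxy-4-(3-methylbut-2-enyloxy)phenyl]-3,7-dioxabicyclo[3.3.0]octan-2-ol F1. Arylmagnesium bromide 16 (3 equiv, THF, 0 °C) adds to its hydroxy aldehyde tautomer to give the diol [4-(tert-butyldimethylsilyloxy)-3-methoxyphenyl]{(3R,4R,5S)-4-(hydroxymethyl)-5-[3-methoxy-4-(3-methylbut-2-enyloxy)phenyl]oxolan-3-yl}methanol F2 as a carbinol mixture. CSA (cat.) in CH2Cl2 at 0 °C then ionises the new para-silyloxybenzylic alcohol, and the neighbouring hydroxymethyl group closes ring 1 with the aryl group exo, giving 18.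

Second: step 1. The butenolide may be consumed by base-promoted ring opening or oligomerisation, the vinyl donor may be lost by protodeboronation, or enantioface discrimination may be insufficient. The fallback sets out from 1 and comes back at 2, obtaining the stereocentre by classical resolution instead of asymmetric catalysis. Copper-mediated conjugate addition of vinylmagnesium bromide (CuI, THF, −40 °C) gives racemic 4-ethenyloxolan-2-one F3. Heating with (S)-1-phenylethylamine opens the lactone to two diastereomeric hydroxy amides, from which (3S)-3-(hydroxymethyl)-N-[(1S)-1-phenylethyl]pent-4-enamide F4 is separated by crystallisation or chromatography from (3R)-3-(hydroxymethyl)-N-[(1S)-1-phenylethyl]pent-4-enamide F5. Hydrolysis of F4 (aq H2SO4, dioxane, reflux) with relactonisation returns 2.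

Third: step 8. The sulfinic acid may ionise the aryl prenyl ether, with loss or allylic transposition of the prenyl group, or the acetal exchange may stop short of completion. The fallback sets out from 10 and comes back at 13, changing the order of events so that no prenyl ether meets the acid. Compound 10 is treated with PhSO2H/CaCl2 in CH2Cl2 to give (1R,5R,6S)-6-[3-methoxy-4-(triisopropylsilyloxy)phenyl]-2-(phenylsulfonyl)-3,7-dioxabicyclo[3.3.0]octane F6. The silyl-to-prenyl exchange (Bu4NF, THF, 0 °C, then prenyl bromide) is then carried out on F6 through the tetrabutylammonium phenoxide of the desilylated sulfone F7, giving 13.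

Further compounds
F1 | step 10 | (1R,5R,6S)-6-[3-methoxy-4-(3-methylbut-2-enyloxy)phenyl]-3,7-dioxabicyclo[3.3.0]octan-2-ol, both C2 anomers | OC1OC[C@H]2[C@@H]1CO[C@@H]2c1ccc(OCC=C(C)C)c(OC)c1
F2 | step 10 | [4-(tert-butyldimethylsilyloxy)-3-methoxyphenyl]{(3R,4R,5S)-4-(hydroxymethyl)-5-[3-methoxy-4-(3-methylbut-2-enyloxy)phenyl]oxolan-3-yl}methanol, both carbinol epimers | OC(c1ccc(O[Si](C)(C)C(C)(C)C)c(OC)c1)[C@H]1CO[C@H](c2ccc(OCC=C(C)C)c(OC)c2)[C@H]1CO
F3 | step 1 | racemic 4-ethenyloxolan-2-one | C=CC1COC(=O)C1
F4 | step 1 | (3S)-3-(hydroxymethyl)-N-[(1S)-1-phenylethyl]pent-4-enamide | C=C[C@@H](CO)CC(=O)N[C@@H](C)c1ccccc1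
F5 | step 1 | (3R)-3-(hydroxymethyl)-N-[(1S)-1-phenylethyl]pent-4-enamide | C=C[C@H](CO)CC(=O)N[C@@H](C)c1ccccc1
F6 | step 8 | (1R,5R,6S)-6-[3-methoxy-4-(triisopropylsilyloxy)phenyl]-2-(phenylsulfonyl)-3,7-dioxabicyclo[3.3.0]octane, both C2 anomers | O=S(=O)(c1ccccc1)C1OC[C@H]2[C@@H]1CO[C@@H]2c1ccc(O[Si](C(C)C)(C(C)C)C(C)C)c(OC)c1
F7 | step 8 | tetrabutylammonium phenoxide of the desilylated sulfone F6 | O=S(=O)(c1ccccc1)C1OC[C@H]2[C@@H]1CO[C@@H]2c1ccc([O-])c(OC)c1.CCCC[N+](CCCC)(CCCC)CCCC
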